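**Retrosynthetic overview**

1. Lactone A (the lactone on C3) is added last. The C3–C18 bond comes from a reductive vinylogous Mannich addition of a 2-silyloxyfuran to the C3 lactam of bicyclic lactam 25, followed by hydrogenation.
2. Key disconnection: the C1–C2 bond of the five-membered ring (N4, C9a, C1, C2, C3), formed by ring-closing metathesis of N-acryloyl-2-vinylazepane 23 and then hydrogenated. The enabling feature is that the methylene carbons C1 and C2 lie between the two N-bound carbons of that ring, so C3 can be carried as a lactam carbonyl (C2–C3 is then an acryloyl group on N4) and C9a as an allylic amine carbon (C1 is its vinyl group).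
3. The C9a–N4 bond and that vinyl group both come from one Overman rearrangement of an (E)-allylic imidate. The azepane ring (N4, C5–C9, C9a) is closed by N-alkylation with a C5 chloride.
4. C9 and C10 are set together by an Ireland–Claisen rearrangement (chirality from (S)-but-3-ene-1,2-diol), C11 by Felkin–Anh reduction, and C13 by a chiral zinc homoenolate, so lactone B is complete before nitrogen enters.
5. Order of ring formation: lactone B, azepane, pyrrolidinone ring (key step), lactone A.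

Key step: step 12

Remark: atom numbers are those of the octahydropyrrolo[1,2-a]azepine core (N4, ring-fusion carbon C9a); C10 is the ethyl-bearing carbon, C11–C14 are lactone B and C18–C21 are lactone A. Both chiral starting materials are assumed to be available in the enantiomer named.

**Route**

Step 1
Reactants: 1 (2S)-but-3-ene-1,2-diol
Product: 2 (2S)-1-{[tert-butyl(dimethyl)silyl]oxy}but-3-en-2-ol
Conditions: t-BuMe2SiCl (1.05 equiv), imidazole, CH2Cl2, −20 to 0 °C
Reagents that add atoms: tert-butyl(chloro)dimethylsilane, CC(C)(C)[Si](C)(C)Cl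
Why: Silyl ether formation is much faster at the unhindered primary hydroxyl than at the secondary allylic one, so the carbinol that will steer the Claisen step stays free and its configuration is untouched.

Step 2
Reactants: 2 (2S)-1-{[tert-butyl(dimethyl)silyl]oxy}but-3-en-2-ol; 3 6-chlorohex-1-ene
Product: 4 (2S,3E)-1-{[tert-butyl(dimethyl)silyl]oxy}-8-chlorooct-3-en-2-ol
Conditions: second-generation Grubbs catalyst RuCl2(=CHPh)(PCy3)(H2IMes) (3 mol %), 3 (3 equiv), CH2Cl2, 40 °C
Reagents that add atoms: 6-chlorohex-1-ene (3), C=CCCCCCl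
Why: Olefin cross-metathesis between a hindered allylic alcohol (slow to homodimerise) and an excess of an unhindered terminal alkene should give the thermodynamically preferred (E)-alkene without touching the stereocentre.

Step 3
Reactants: 4 (2S,3E)-1-{[tert-butyl(dimethyl)silyl]oxy}-8-chlorooct-3-en-2-ol; 5 butanoyl chloride
Product: 6 (2S,3E)-1-{[tert-butyl(dimethyl)silyl]oxy}-8-chlorooct-3-en-2-yl butanoate
Conditions: pyridine, DMAP (cat.), CH2Cl2, 0 °C
Reagents that add atoms: butanoyl chloride (5), CCCC(Cl)=O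
Why: Standard esterification of the secondary allylic alcohol with retention installs the butanoate whose α-carbon becomes C10.

Step 4
Reactants: 6 (2S,3E)-1-{[tert-butyl(dimethyl)silyl]oxy}-8-chlorooct-3-en-2-yl butanoate
Product: 9 (2S,3S,4E)-6-{[tert-butyl(dimethyl)silyl]oxy}-3-(4-chlorobutyl)-2-ethylhex-4-enoic acid, via silyl ketene acetal 7 (not isolated), via trimethylsilyl ester 8 (not isolated)
Conditions: LiN(i-Pr)2, THF, −78 °C; Me3SiCl, Et3N, −78 to 25 °C, then 60 °C; H2O work-up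
Reagents that add atoms: chlorotrimethylsilane, C[Si](C)(C)Cl (silicon of 7 and 8 only)
Why: Ireland–Claisen rearrangement, in which kinetic deprotonation in THF gives the (E)-silyl ketene acetal and the chair transition state with the CH2OSi group equatorial transfers the carbinol configuration to C9, sets C10 anti to it (ethyl axial) and creates the (E)-alkene.

Step 5
Reactants: 9 (2S,3S,4E)-6-{[tert-butyl(dimethyl)silyl]oxy}-3-(4-chlorobutyl)-2-ethylhex-4-enoic acid; 10 methyl (2R)-3-bromo-2-methylpropanoate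
Product: 13 methyl (2S,5S,6S,7E)-9-{[tert-butyl(dimethyl)silyl]oxy}-6-(4-chlorobutyl)-5-ethyl-2-methyl-4-oxonon-7-enoate, via acid chloride 11 (not isolated), via organozinc bromide 12 (not isolated)
Conditions: (a) 9, 1-chloro-N,N,2-trimethylprop-1-en-1-amine, CH2Cl2, 0 °C; (b) 10, Zn, LiCl, THF, 25 °C; (c) solutions (a) and (b), Pd(PPh3)4 (5 mol %), THF, 0 to 25 °C
Reagents that add atoms: methyl (2R)-3-bromo-2-methylpropanoate (10), BrC[C@H](C)C(=O)OC; 1-chloro-N,N,2-trimethylprop-1-en-1-amine, CC(C)=C(Cl)N(C)C (chlorine of 11 only); zinc, [Zn] (in 12 only)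
Why: Negishi acylation, in which the acid chloride made under neutral conditions (no ketene, so C10 is preserved) couples with the ester-bearing alkylzinc bromide, whose methyl stereocentre (future C13) is remote from the carbon–zinc bond and therefore configurationally safe.

Step 6
Reactants: 13 methyl (2S,5S,6S,7E)-9-{[tert-butyl(dimethyl)silyl]oxy}-6-(4-chlorobutyl)-5-ethyl-2-methyl-4-oxonon-7-enoate
Product: 15 (3S,5R)-5-[(3S,4S,5E)-7-{[tert-butyl(dimethyl)silyl]oxy}-4-(4-chlorobutyl)hept-5-en-3-yl]-3-methyloxolan-2-one, via hydroxy ester 14 (not isolated)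
Conditions: LiBH(s-Bu)3, THF, −78 °C; AcOH; then PPTS (cat.), toluene, 60 °C
Reagents that add atoms: none
Why: Felkin–Anh-controlled reduction by a bulky hydride (attack anti to the branched C9 substituent on the α-stereocentre C10) should set the C11 carbinol, and acid-catalysed lactonisation of the γ-hydroxy ester then closes lactone B with its methyl group already trans to the side chain.

Step 7
Reactants: 15 (3S,5R)-5-[(3S,4S,5E)-7-{[tert-butyl(dimethyl)silyl]oxy}-4-(4-chlorobutyl)hept-5-en-3-yl]-3-methyloxolan-2-one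
Product: 16 (3S,5R)-5-[(3S,4S,5E)-4-(4-chlorobutyl)-7-hydroxyhept-5-en-3-yl]-3-methyloxolan-2-one
Conditions: HF·pyridine, pyridine, THF, 0 to 25 °C
Reagents that add atoms: none
Why: Fluoride-mediated desilylation under buffered conditions cleaves the primary silyl ether without opening or epimerising the lactone.

Step 8
Reactants: 16 (3S,5R)-5-[(3S,4S,5E)-4-(4-chlorobutyl)-7-hydroxyhept-5-en-3-yl]-3-methyloxolan-2-one
Product: 17 (2E,4S,5S)-4-(4-chlorobutyl)-5-[(2R,4S)-4-methyl-5-oxooxolan-2-yl]hept-2-en-1-yl 2,2,2-trichloroethanimidate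
Conditions: Cl3CCN, DBU (10 mol %), CH2Cl2, 0 °C
Reagents that add atoms: trichloroacetonitrile, ClC(Cl)(Cl)C#N
Why: Base-catalysed addition of the primary allylic alcohol to the electron-poor nitrile (imidate formation) is fast, and nothing else in the molecule reacts with the reagent.

Step 9
Reactants: 17 (2E,4S,5S)-4-(4-chlorobutyl)-5-[(2R,4S)-4-methyl-5-oxooxolan-2-yl]hept-2-en-1-yl 2,2,2-trichloroethanimidate
Product: 18 2,2,2-trichloro-N-{(3S,4R,5S)-4-(4-chlorobutyl)-5-[(2R,4S)-4-methyl-5-oxooxolan-2-yl]hept-1-en-3-yl}acetamide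
Conditions: (R)-COP-Cl, [Pd(μ-Cl)(C39H33CoNO)]2 (5 mol %), CH2Cl2, 38 °C
Reagents that add atoms: none
Why: Catalytic asymmetric Overman rearrangement, in which the chiral palladacycle activates the (E)-alkene for attack by the imidate nitrogen ([3,3] overall), so the catalyst antipode chosen should fix C9a as S while transposing the alkene into the terminal vinyl group that becomes C1.

Step 10
Reactants: 18 2,2,2-trichloro-N-{(3S,4R,5S)-4-(4-chlorobutyl)-5-[(2R,4S)-4-methyl-5-oxooxolan-2-yl]hept-1-en-3-yl}acetamide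
Product: 21 (3S,5R)-5-{(1S)-1-[(2S,3R)-2-ethenylazepan-3-yl]propyl}-3-methyloxolan-2-one, via open-chain amino carboxylate 19 (not isolated), via azepane hydroxy carboxylate 20 (not isolated)
Conditions: NaOH (aq.), EtOH, 25 °C; then NaI (cat.), 70 °C, high dilution; then HCl (aq.) to pH 1, 25 °C; NaHCO3 work-up
Reagents that add atoms: sodium hydroxide, [Na+].[OH-] (oxygen and sodium of 19 and 20 only)
Why: Hydroxide cleaves the electron-poor trichloroacetamide (and reversibly opens the lactone), the freed primary amine closes the azepane by 7-exo-tet displacement of the primary chloride without touching C9a, and acidification re-closes lactone B from the γ-hydroxy acid.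

Step 11
Reactants: 21 (3S,5R)-5-{(1S)-1-[(2S,3R)-2-ethenylazepan-3-yl]propyl}-3-methyloxolan-2-one; 22 prop-2-enoyl chloride
Product: 23 (3S,5R)-5-{(1S)-1-[(2S,3R)-2-ethenyl-1-(prop-2-enoyl)azepan-3-yl]propyl}-3-methyloxolan-2-one
Conditions: Et3N, CH2Cl2, −20 °C
Reagents that add atoms: prop-2-enoyl chloride (22), C=CC(Cl)=O
Why: N-acylation of the secondary amine at low temperature (Schotten–Baumann-type amide formation) outruns aza-Michael addition and installs C2 and C3.

Step 12
Reactants: 23 (3S,5R)-5-{(1S)-1-[(2S,3R)-2-ethenyl-1-(prop-2-enoyl)azepan-3-yl]propyl}-3-methyloxolan-2-one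
Product: 24 (9R,9aS)-9-{(1S)-1-[(2R,4S)-4-methyl-5-oxooxolan-2-yl]propyl}-5,6,7,8,9,9a-hexahydro-3H-pyrrolo[1,2-a]azepin-3-one
Conditions: second-generation Grubbs catalyst RuCl2(=CHPh)(PCy3)(H2IMes) (5 mol %), toluene (0.005 M), 80 °C
Reagents that add atoms: none
Why: The ruthenium alkylidene loads onto the unhindered vinyl group on C9a and adds intramolecularly to the acrylamide C=C, and cycloreversion of the ruthenacyclobutane releases ethylene and forms the C1=C2 bond; the closest known reaction type is ring-closing metathesis of N-acryloyl 2-vinyl cyclic amines to bicyclic α,β-unsaturated γ-lactams. It closes the five-membered lactam ring (N4–C3–C2–C1–C9a) in an ordinary five-membered ring-closing mode with both olefinic carbons inside the ring, so only the (Z)-alkene can form. No stereocentre is created, and C9a and C9 are carried through unchanged because the amide nitrogen is non-basic and the C9a–H bond of 23 is not activated. In this one operation the acryloyl unit delivers C2 and C3, completes the bicyclic pyrrolo[1,2-a]azepine nucleus and leaves C3 at the lactam level needed for the later attachment of lactone A. The step needs cyclisation to win over dimerisation and alkene migration, which is secured by high dilution, by the amide rotamer that holds the acryloyl alkene next to the C9a vinyl group, and by 23 containing no other alkene.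

Step 13
Reactants: 24 (9R,9aS)-9-{(1S)-1-[(2R,4S)-4-methyl-5-oxooxolan-2-yl]propyl}-5,6,7,8,9,9a-hexahydro-3H-pyrrolo[1,2-a]azepin-3-one
Product: 25 (9R,9aS)-9-{(1S)-1-[(2R,4S)-4-methyl-5-oxooxolan-2-yl]propyl}octahydro-3H-pyrrolo[1,2-a]azepin-3-one
Conditions: H2 (1 atm), Pd/C, EtOAc, 25 °C
Reagents that add atoms: none
Why: Heterogeneous hydrogenation saturates only the conjugated C1=C2 bond, creates no stereocentre and leaves lactam and lactone intact.

Step 14
Reactants: 26 3-methylfuran-2(5H)-one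
Product: 27 triisopropyl[(3-methylfuran-2-yl)oxy]silane
Conditions: i-Pr3SiOSO2CF3, Et3N, CH2Cl2, 0 °C
Reagents that add atoms: triisopropylsilyl trifluoromethanesulfonate, CC(C)[Si](OS(=O)(=O)C(F)(F)F)(C(C)C)C(C)C
Why: Soft enolisation and O-silylation of the butenolide give the aromatic 2-silyloxyfuran, the vinylogous nucleophile for the next step.

Step 15
Reactants: 25 (9R,9aS)-9-{(1S)-1-[(2R,4S)-4-methyl-5-oxooxolan-2-yl]propyl}octahydro-3H-pyrrolo[1,2-a]azepin-3-one; 27 triisopropyl[(3-methylfuran-2-yl)oxy]silane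
Product: 30 (5S)-3-methyl-5-[(3S,9R,9aS)-9-{(1S)-1-[(2R,4S)-4-methyl-5-oxooxolan-2-yl]propyl}octahydro-1H-pyrrolo[1,2-a]azepin-3-yl]furan-2(5H)-one, via silyl hemiaminal 28 (not isolated), via iminium trifluoroacetate 29 (not isolated)
Conditions: IrCl(CO)(PPh3)2 (1 mol %), (HMe2Si)2O, toluene, 25 °C; then 27, CF3CO2H, CH2Cl2, −78 to 0 °C; NaHCO3 work-up
Reagents that add atoms: triisopropyl[(3-methylfuran-2-yl)oxy]silane (27), Cc1ccoc1O[Si](C(C)C)(C(C)C)C(C)C; 1,1,3,3-tetramethyldisiloxane, C[SiH](C)O[SiH](C)C (silyl group of 28 only); trifluoroacetic acid, OC(=O)C(F)(F)F (counter-ion of 29 only)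
Why: Iridium-catalysed hydrosilylation should reduce the tertiary lactam chemoselectively beside the lactone to the silyl hemiaminal, acid turns this into the C3 iminium ion, and vinylogous Mannich addition of the silyloxyfuran on the face opposite the C9 carbon at C9a (3,9a-trans) through the usual threo-selective arrangement sets C3 and C18.

Step 16
Reactants: 30 (5S)-3-methyl-5-[(3S,9R,9aS)-9-{(1S)-1-[(2R,4S)-4-methyl-5-oxooxolan-2-yl]propyl}octahydro-1H-pyrrolo[1,2-a]azepin-3-yl]furan-2(5H)-one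
Product: 31 (3S,5S)-3-methyl-5-[(3S,9R,9aS)-9-{(1S)-1-[(2R,4S)-4-methyl-5-oxooxolan-2-yl]propyl}octahydro-1H-pyrrolo[1,2-a]azepin-3-yl]oxolan-2-one
Conditions: H2 (1 atm), Pd/C, AcOH–EtOAc, 25 °C
Reagents that add atoms: none
Why: Heterogeneous hydrogenation should add hydrogen to the butenolide face opposite the bulky substituent on C18, placing the C20 methyl group cis to it and completing lactone A.

**Compound list**

1 | (2S)-but-3-ene-1,2-diol | OC[C@@H](O)C=C | starting material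
2 | (2S)-1-{[tert-butyl(dimethyl)silyl]oxy}but-3-en-2-ol | CC(C)(C)[Si](C)(C)OC[C@@H](O)C=C | intermediate
3 | 6-chlorohex-1-ene | C=CCCCCCl | starting material
4 | (2S,3E)-1-{[tert-butyl(dimethyl)silyl]oxy}-8-chlorooct-3-en-2-ol | CC(C)(C)[Si](C)(C)OC[C@@H](O)/C=C/CCCCCl | intermediate
5 | butanoyl chloride | CCCC(Cl)=O | starting material
6 | (2S,3E)-1-{[tert-butyl(dimethyl)silyl]oxy}-8-chlorooct-3-en-2-yl butanoate | CCCC(=O)O[C@H](CO[Si](C)(C)C(C)(C)C)/C=C/CCCCCl | intermediate
7 | tert-butyl{[(2S,3E)-8-chloro-2-({(1E)-1-[(trimethylsilyl)oxy]but-1-en-1-yl}oxy)oct-3-en-1-yl]oxy}dimethylsilane (silyl ketene acetal) | CC/C=C(/O[Si](C)(C)C)O[C@H](CO[Si](C)(C)C(C)(C)C)/C=C/CCCCCl | intermediate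
8 | trimethylsilyl (2S,3S,4E)-6-{[tert-butyl(dimethyl)silyl]oxy}-3-(4-chlorobutyl)-2-ethylhex-4-enoate | CC[C@@H]([C@H](/C=C/CO[Si](C)(C)C(C)(C)C)CCCCCl)C(=O)O[Si](C)(C)C | intermediate
9 | (2S,3S,4E)-6-{[tert-butyl(dimethyl)silyl]oxy}-3-(4-chlorobutyl)-2-ethylhex-4-enoic acid | CC[C@@H]([C@H](/C=C/CO[Si](C)(C)C(C)(C)C)CCCCCl)C(O)=O | intermediate
10 | methyl (2R)-3-bromo-2-methylpropanoate | BrC[C@H](C)C(=O)OC | starting material
11 | (2S,3S,4E)-6-{[tert-butyl(dimethyl)silyl]oxy}-3-(4-chlorobutyl)-2-ethylhex-4-enoyl chloride | CC[C@@H]([C@H](/C=C/CO[Si](C)(C)C(C)(C)C)CCCCCl)C(Cl)=O | intermediate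
12 | bromo[(2R)-3-methoxy-2-methyl-3-oxopropyl]zinc | Br[Zn]C[C@H](C)C(=O)OC | intermediate
13 | methyl (2S,5S,6S,7E)-9-{[tert-butyl(dimethyl)silyl]oxy}-6-(4-chlorobutyl)-5-ethyl-2-methyl-4-oxonon-7-enoate | CC[C@@H]([C@H](/C=C/CO[Si](C)(C)C(C)(C)C)CCCCCl)C(=O)C[C@H](C)C(=O)OC | intermediate
14 | methyl (2S,4R,5S,6S,7E)-9-{[tert-butyl(dimethyl)silyl]oxy}-6-(4-chlorobutyl)-5-ethyl-4-hydroxy-2-methylnon-7-enoate | CC[C@@H]([C@H](/C=C/CO[Si](C)(C)C(C)(C)C)CCCCCl)[C@H](O)C[C@H](C)C(=O)OC | intermediate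
15 | (3S,5R)-5-[(3S,4S,5E)-7-{[tert-butyl(dimethyl)silyl]oxy}-4-(4-chlorobutyl)hept-5-en-3-yl]-3-methyloxolan-2-one | CC[C@@H]([C@H](/C=C/CO[Si](C)(C)C(C)(C)C)CCCCCl)[C@H]1C[C@H](C)C(=O)O1 | intermediate
16 | (3S,5R)-5-[(3S,4S,5E)-4-(4-chlorobutyl)-7-hydroxyhept-5-en-3-yl]-3-methyloxolan-2-one | CC[C@@H]([C@H](/C=C/CO)CCCCCl)[C@H]1C[C@H](C)C(=O)O1 | intermediate
17 | (2E,4S,5S)-4-(4-chlorobutyl)-5-[(2R,4S)-4-methyl-5-oxooxolan-2-yl]hept-2-en-1-yl 2,2,2-trichloroethanimidate | CC[C@@H]([C@H](/C=C/COC(=N)C(Cl)(Cl)Cl)CCCCCl)[C@H]1C[C@H](C)C(=O)O1 | intermediate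
18 | 2,2,2-trichloro-N-{(3S,4R,5S)-4-(4-chlorobutyl)-5-[(2R,4S)-4-methyl-5-oxooxolan-2-yl]hept-1-en-3-yl}acetamide | CC[C@@H]([C@H]([C@@H](NC(=O)C(Cl)(Cl)Cl)C=C)CCCCCl)[C@H]1C[C@H](C)C(=O)O1 | intermediate
19 | sodium (2S,4R,5S,6R,7S)-7-amino-6-(4-chlorobutyl)-5-ethyl-4-hydroxy-2-methylnon-8-enoate | CC[C@@H]([C@H]([C@@H](N)C=C)CCCCCl)[C@H](O)C[C@H](C)C(=O)[O-].[Na+] | intermediate
20 | sodium (2S,4R,5S)-5-[(2S,3R)-2-ethenylazepan-3-yl]-4-hydroxy-2-methylheptanoate | CC[C@@H]([C@H]1CCCCN[C@H]1C=C)[C@H](O)C[C@H](C)C(=O)[O-].[Na+] | intermediate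
21 | (3S,5R)-5-{(1S)-1-[(2S,3R)-2-ethenylazepan-3-yl]propyl}-3-methyloxolan-2-one | CC[C@@H]([C@H]1CCCCN[C@H]1C=C)[C@H]1C[C@H](C)C(=O)O1 | intermediate
22 | prop-2-enoyl chloride | C=CC(Cl)=O | starting material
23 | (3S,5R)-5-{(1S)-1-[(2S,3R)-2-ethenyl-1-(prop-2-enoyl)azepan-3-yl]propyl}-3-methyloxolan-2-one | CC[C@@H]([C@H]1CCCCN(C(=O)C=C)[C@H]1C=C)[C@H]1C[C@H](C)C(=O)O1 | intermediate
24 | (9R,9aS)-9-{(1S)-1-[(2R,4S)-4-methyl-5-oxooxolan-2-yl]propyl}-5,6,7,8,9,9a-hexahydro-3H-pyrrolo[1,2-a]azepin-3-one | CC[C@@H]([C@H]1CCCCN2[C@H]1C=CC2=O)[C@H]1C[C@H](C)C(=O)O1 | intermediate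
25 | (9R,9aS)-9-{(1S)-1-[(2R,4S)-4-methyl-5-oxooxolan-2-yl]propyl}octahydro-3H-pyrrolo[1,2-a]azepin-3-one | CC[C@@H]([C@H]1CCCCN2[C@H]1CCC2=O)[C@H]1C[C@H](C)C(=O)O1 | intermediate
26 | 3-methylfuran-2(5H)-one | CC1=CCOC1=O | starting material
27 | triisopropyl[(3-methylfuran-2-yl)oxy]silane | Cc1ccoc1O[Si](C(C)C)(C(C)C)C(C)C | intermediate
28 | (3S,5R)-3-methyl-5-{(1S)-1-[(9R,9aS)-3-[(1,1,3,3-tetramethyldisiloxanyl)oxy]octahydro-1H-pyrrolo[1,2-a]azepin-9-yl]propyl}oxolan-2-one (both C3 epimers) | CC[C@@H]([C@H]1CCCCN2[C@H]1CCC2O[Si](C)(C)O[SiH](C)C)[C@H]1C[C@H](C)C(=O)O1 | intermediate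
29 | (9R,9aS)-9-{(1S)-1-[(2R,4S)-4-methyl-5-oxooxolan-2-yl]propyl}-1,2,5,6,7,8,9,9a-octahydropyrrolo[1,2-a]azepin-4-ium trifluoroacetate | CC[C@@H]([C@H]1CCCC[N+]2=CCC[C@@H]12)[C@H]1C[C@H](C)C(=O)O1.[O-]C(=O)C(F)(F)F | intermediate
30 | (5S)-3-methyl-5-[(3S,9R,9aS)-9-{(1S)-1-[(2R,4S)-4-methyl-5-oxooxolan-2-yl]propyl}octahydro-1H-pyrrolo[1,2-a]azepin-3-yl]furan-2(5H)-one | CC[C@@H]([C@H]1CCCCN2[C@H]1CC[C@H]2[C@@H]1C=C(C)C(=O)O1)[C@H]1C[C@H](C)C(=O)O1 | intermediate
31 | (3S,5S)-3-methyl-5-[(3S,9R,9aS)-9-{(1S)-1-[(2R,4S)-4-methyl-5-oxooxolan-2-yl]propyl}octahydro-1H-pyrrolo[1,2-a]azepin-3-yl]oxolan-2-one (CNP0135535.1) | CC[C@@H]([C@H]1CCCCN2[C@H]1CC[C@H]2[C@@H]1C[C@H](C)C(=O)O1)[C@H]1C[C@H](C)C(=O)O1 | target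

**Step count and risks**

Total step count: 16. Longest linear sequence: 15 steps (steps 1–13, 15 and 16; step 14 makes the silyloxyfuran on a side branch).

The three steps most likely to fail:

Step 15. The hydrosilylation may not discriminate cleanly between lactam and lactone, and the vinylogous Mannich addition may show poor facial or threo/erythro selectivity. The fallback sets out from 21 and comes back at 30; it makes the C3 iminium ion from an amino acid instead of from the lactam and still forms the C1–C2 bond by ring-closing metathesis. Amine 21 is combined with glyoxylic acid and the 2,4,6-trivinylcyclotriboroxane–pyridine complex (Petasis three-component reaction, CH2Cl2, 25 °C) to give 2-[(2S,3R)-2-ethenyl-3-{(1S)-1-[(2R,4S)-4-methyl-5-oxooxolan-2-yl]propyl}azepan-1-yl]but-3-enoic acid F1 (the configuration of the new carbon is irrelevant). Ring-closing metathesis of its p-toluenesulfonate salt with the second-generation Grubbs catalyst should give (9R,9aS)-9-{(1S)-1-[(2R,4S)-4-methyl-5-oxooxolan-2-yl]propyl}-5,6,7,8,9,9a-hexahydro-3H-pyrrolo[1,2-a]azepine-3-carboxylic acid F2, and hydrogenation (H2, Pd/C) the saturated amino acid (9R,9aS)-9-{(1S)-1-[(2R,4S)-4-methyl-5-oxooxolan-2-yl]propyl}octahydro-1H-pyrrolo[1,2-a]azepine-3-carboxylic acid F3. Treatment with POCl3 (decarbonylative iminium formation) should generate the same cation as in 29, which is trapped in the same flask with 27 to give 30.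

Step 9. The chiral catalyst and the neighbouring C9 stereocentre may be mismatched, leading to slow rearrangement, poor facial selectivity or elimination of trichloroacetamide. The fallback sets out from 16 and comes back at 21; it forms the C9a–N bond and the azepane in one intramolecular allylic amination. The chloride of 16 is displaced with NaN3 (DMF, 60 °C) to give (3S,5R)-5-[(3S,4S,5E)-4-(4-azidobutyl)-7-hydroxyhept-5-en-3-yl]-3-methyloxolan-2-one F4. Methyl chloroformate and pyridine convert this into (2E,4S,5S)-4-(4-azidobutyl)-5-[(2R,4S)-4-methyl-5-oxooxolan-2-yl]hept-2-en-1-yl methyl carbonate F5. Staudinger reduction (PPh3, THF–H2O) gives (2E,4S,5S)-4-(4-aminobutyl)-5-[(2R,4S)-4-methyl-5-oxooxolan-2-yl]hept-2-en-1-yl methyl carbonate F6, which is cyclised at once with [Ir(cod)Cl]2 and a chiral phosphoramidite ligand (THF, 25 °C). The tether allows attack only at the internal allyl terminus, giving the 2-vinylazepane 21, and the ligand antipode controls C9a.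

Step 6. Hydride delivery to the α-branched ketone may show poor or reversed facial selectivity at C11. The fallback sets out from 13 and comes back at 15; it makes the C11 epimer on purpose and inverts it during ring closure. Reagent-controlled Corey–Bakshi–Shibata reduction (oxazaborolidine antipode chosen for the 4S alcohol, catecholborane, −78 °C) should give methyl (2S,4S,5S,6S,7E)-9-{[tert-butyl(dimethyl)silyl]oxy}-6-(4-chlorobutyl)-5-ethyl-4-hydroxy-2-methylnon-7-enoate F7. Saponification with LiOH (THF–H2O) gives (2S,4S,5S,6S,7E)-9-{[tert-butyl(dimethyl)silyl]oxy}-6-(4-chlorobutyl)-5-ethyl-4-hydroxy-2-methylnon-7-enoic acid F8, and Mitsunobu lactonisation (PPh3, diisopropyl azodicarboxylate, toluene) closes lactone B with inversion at C11 to give 15.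

Further compounds
F1 | step 15 | 2-[(2S,3R)-2-ethenyl-3-{(1S)-1-[(2R,4S)-4-methyl-5-oxooxolan-2-yl]propyl}azepan-1-yl]but-3-enoic acid | CC[C@@H]([C@H]1CCCCN(C(C=C)C(O)=O)[C@H]1C=C)[C@H]1C[C@H](C)C(=O)O1
F2 | step 15 | (9R,9aS)-9-{(1S)-1-[(2R,4S)-4-methyl-5-oxooxolan-2-yl]propyl}-5,6,7,8,9,9a-hexahydro-3H-pyrrolo[1,2-a]azepine-3-carboxylic acid | CC[C@@H]([C@H]1CCCCN2[C@H]1C=CC2C(O)=O)[C@H]1C[C@H](C)C(=O)O1
F3 | step 15 | (9R,9aS)-9-{(1S)-1-[(2R,4S)-4-methyl-5-oxooxolan-2-yl]propyl}octahydro-1H-pyrrolo[1,2-a]azepine-3-carboxylic acid | CC[C@@H]([C@H]1CCCCN2[C@H]1CCC2C(O)=O)[C@H]1C[C@H](C)C(=O)O1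
F4 | step 9 | (3S,5R)-5-[(3S,4S,5E)-4-(4-azidobutyl)-7-hydroxyhept-5-en-3-yl]-3-methyloxolan-2-one | CC[C@@H]([C@H](/C=C/CO)CCCCN=[N+]=[N-])[C@H]1C[C@H](C)C(=O)O1
F5 | step 9 | (2E,4S,5S)-4-(4-azidobutyl)-5-[(2R,4S)-4-methyl-5-oxooxolan-2-yl]hept-2-en-1-yl methyl carbonate | CC[C@@H]([C@H](/C=C/COC(=O)OC)CCCCN=[N+]=[N-])[C@H]1C[C@H](C)C(=O)O1
F6 | step 9 | (2E,4S,5S)-4-(4-aminobutyl)-5-[(2R,4S)-4-methyl-5-oxooxolan-2-yl]hept-2-en-1-yl methyl carbonate | CC[C@@H]([C@H](/C=C/COC(=O)OC)CCCCN)[C@H]1C[C@H](C)C(=O)O1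
F7 | step 6 | methyl (2S,4S,5S,6S,7E)-9-{[tert-butyl(dimethyl)silyl]oxy}-6-(4-chlorobutyl)-5-ethyl-4-hydroxy-2-methylnon-7-enoate | CC[C@@H]([C@H](/C=C/CO[Si](C)(C)C(C)(C)C)CCCCCl)[C@@H](O)C[C@H](C)C(=O)OC
F8 | step 6 | (2S,4S,5S,6S,7E)-9-{[tert-butyl(dimethyl)silyl]oxy}-6-(4-chlorobutyl)-5-ethyl-4-hydroxy-2-methylnon-7-enoic acid | CC[C@@H]([C@H](/C=C/CO[Si](C)(C)C(C)(C)C)CCCCCl)[C@@H](O)C[C@H](C)C(O)=O
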